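Time comes here in steps of 2.5 min, so I reckon the flask portion by portion, by hand.

all flasks: free catalyst 1.1 mM

|  | substrate | remark | time |
|---|---|---|---|
| oak | 0.075 M (in portions, 4) | run made earlier; portions every 2.5 min |  |
| flask | 0.050 M (in portions, 4) | the portions of substrate follow each other after 2.5 min, the first at the start | 10 min |
- oak (time / min: product / %, substrate / %): 0.667: 4.4, 8.6; 1.33: 6.7, 4.4; 2.00: 7.8, 2.3; 2.50: 8.5, 1.6; 3.00: 11.8, 11.5

(scatter of a reading: 0.3 percentage points)
1. how much product the flask holds at 10 min, in percent of the substrate charged
2. how much substrate the flask holds at 10 min, in percent of the substrate charged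
3. how much homo dimer A the flask holds at 10 min, in percent of the substrate charged
- percentages count the substrate that a species holds: one homo dimer A counts as two

In the oak run, product gained from 0.667 min to 2.50 min, over the area under substrate, reads as a pseudo-first-order constant k of 0.545 min⁻¹. I take homo dimer A as second order in substrate; the reciprocal of substrate then obeys a linear equation, which integrates in closed form. One number carries the result: the portion number g, the dimer rate over the product rate when substrate stands at one portion. The substrate read at 2.50 min makes it 4.04 in the oak run. It scales with portion size, so this flask has 2.69.

The ladder in this flask starts with the dimer clock at a fresh portion, 0.682 min, shorter than the product clock, 1.83 min, and that is shorter than the interval. So a portion opens as dimer and ends as product. With s and r the substrate at the start and end of a cycle, in portions, and x = exp(−k·interval) = 0.256, I get r = x·s/(1 + g·s·(1 − x)). The first cycle ends at 0.0853 and later ones at 0.0876. The product share of a portion is ln((1 + g·s)/(1 + g·r))/g: 0.408 first, then 0.429. After 4 cycles I expect 42.4% product, 2.19% substrate and 55.4% homo dimer A.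

The forecast has 40.5% product, 2.6% substrate and 56.9% homo dimer A, on this ground: “dimerisation looks second order and essentially irreversible”.

The flask holds 42.1% product, 2.74% substrate and 55.1% homo dimer A, so substrate stands above my figure.

    catalyst intermediate → free catalyst + product (k = 0.890 s⁻¹)
    2 substrate → homo dimer A (k = 0.820 M⁻¹ s⁻¹)
    substrate + free catalyst ⇌ catalyst intermediate (K = 50.0 M⁻¹, k = 9.30 M⁻¹ s⁻¹)
    2 substrate → homo dimer B (k = 2.30 × 10⁻⁴ M⁻¹ s⁻¹)

At 5.03 min, just after a portion, the forward step into catalyst intermediate uses substrate at 0.43 of the dimer rate, and the intermediate falls back at 0.21 of its rate onward. The neighbour flask with 0.030 M of substrate has a portion number of 1.62, and its cycles end at 0.122. The same rule gives it 51.9% product, and it holds 51.7%.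

The earlier runs and the new flask were generated by integration from invented constants, noise included.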